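The ten-membered carbocycle C1–C10 is not closed as such: C1 and C10, the two carbons of the E-trisubstituted alkene, are first bridged by sulfur in an eleven-membered thiacycle. That larger ring is closed by a chromium Barbier allylation (C7–C8), which sets C7 and C8 from C6 and fuses the lactone. A Ramberg–Bäcklund reaction on the α-chloro sulfone then deletes the sulfur atom: the eleven-membered ring contracts to the ten-membered one and C1=C10 is created in the same operation, while the stereorandom sp3 centres at C1 and C10 converge. The precursor already carries the C4=C5 alkene, the C6–C8 triad and the masked methylene lactone.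

Key step: step 14

Remark: positions follow the germacrane numbering of the target (ring C1–C10, lactone C6–O–C12, C13 exo-methylene, C14 methyl, C15 CH2O); compounds 3–11 are racemic, and compounds 3–22 are mixtures of epimers at the sulfur-bearing carbons (C10, from step 8 also C1), which is immaterial because both become sp2 in step 14.

Step 1
Reactants: 1 (E)-but-2-enal (crotonaldehyde); 2 prop-2-ene-1-thiol
Product: 3 rac-3-(prop-2-en-1-ylsulfanyl)butanal
Conditions: Et3N (cat.), CH2Cl2, 0 °C
Reagents that add atoms: none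
Why: Base-catalysed thia-Michael addition of the thiol to the enal joins C1–S–C10 and brings in C8, C9, C10 and C14; the sulfur-bearing centre is left racemic because it becomes sp2 in step 14.

Step 2
Reactants: 3
Product: 4 rac-1,1-dimethoxy-3-(prop-2-en-1-ylsulfanyl)butane
Conditions: HC(OMe)3, MeOH, PPTS (cat.), rt
Reagents that add atoms: trimethyl orthoformate, COC(OC)OC
Why: Acid-catalysed acetalisation masks the C8 aldehyde against the hydride, Grignard and amide-base steps that follow.

Step 3
Reactants: 4
Product: 5 rac-1,1-dimethoxy-3-(prop-2-en-1-ylsulfonyl)butane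
Conditions: mCPBA (2.2 equiv), NaHCO3, CH2Cl2, 0 °C
Reagents that add atoms: mCPBA (3-chloroperoxybenzoic acid), O=C(OO)c1cccc(Cl)c1
Why: Peracid oxidation of sulfide to sulfone is far faster than epoxidation of the monosubstituted alkene, and is placed here because no electron-rich alkene is yet present.

Step 4
Reactants: 5; 6 4-bromofuran-2(5H)-one
Product: 8 4-[3-(4,4-dimethoxybutan-2-ylsulfonyl)propyl]furan-2(5H)-one, via alkylborane 7 (not isolated)
Conditions: 9-BBN, THF, 0 °C to rt; then 6, PdCl2(dppf), K3PO4 (aq), DMF, rt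
Reagents that add atoms: none
Why: Anti-Markovnikov hydroboration followed by B-alkyl Suzuki–Miyaura coupling with the β-bromo butenolide forms C3–C4, and the butenolide ring holds C6 and C15 cis on C4=C5, which is the ring-trans geometry of the target.

Step 5
Reactants: 8
Product: 10 (2Z)-2-[3-(4,4-dimethoxybutan-2-ylsulfonyl)propyl]hexa-2,5-diene-1,4-diol, via lactol 9 (not isolated)
Conditions: iBu2AlH (DIBAL-H, 1.1 equiv), CH2Cl2, −78 °C; then CH2=CHMgBr (4 equiv), THF, −78 to 0 °C
Reagents that add atoms: vinylmagnesium bromide, C=C[Mg]Br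
Why: DIBAL half-reduction gives the lactol, whose open hydroxy-enal form undergoes 1,2-Grignard addition; the Z alkene is inherited from the ring and the C6 carbinol is formed racemic (resolved in step 7).

Step 6
Reactants: 10
Product: 11 (4Z)-5-{[tert-butyl(diphenyl)silyl]oxymethyl}-8-(4,4-dimethoxybutan-2-ylsulfonyl)octa-1,4-dien-3-ol (racemic carbinol)
Conditions: TBDPSCl, imidazole, CH2Cl2, 0 °C
Reagents that add atoms: tert-butyl(chloro)diphenylsilane, CC(C)(C)[Si](Cl)(c1ccccc1)c1ccccc1
Why: Silylation is selective for the primary allylic C15–OH over the hindered secondary C6–OH.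

Step 7
Reactants: 11
Product: 12 (3S,4Z)-5-{[tert-butyl(diphenyl)silyl]oxymethyl}-8-(4,4-dimethoxybutan-2-ylsulfonyl)octa-1,4-dien-3-ol
Conditions: immobilised Candida antarctica lipase B, vinyl acetate, MTBE, 30 °C, run beyond half conversion
Reagents that add atoms: none
Why: Lipase-catalysed kinetic resolution by enantioselective transesterification; by the empirical size rule for secondary alcohols (vinyl as medium group, the trisubstituted alkenyl residue as large group) the (3R)-alcohol should be acetylated, leaving the (3S)-alcohol, which has the C6 configuration of the target.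

Step 8
Reactants: 12
Product: 13 (3S,4Z)-5-{[tert-butyl(diphenyl)silyl]oxymethyl}-8-chloro-8-(4,4-dimethoxybutan-2-ylsulfonyl)octa-1,4-dien-3-ol
Conditions: LiN(iPr)2 (LDA, 2.2 equiv), THF, −78 °C; then C2Cl6, −78 °C
Reagents that add atoms: hexachloroethane, ClC(Cl)(Cl)C(Cl)(Cl)Cl
Why: After alkoxide formation, kinetic α-sulfonyl deprotonation at the unhindered C1 methylene and electrophilic chlorination install the leaving group for step 14 while the sulfone is still the most acidic C–H site; the new C1 centre is uncontrolled and is removed in step 14.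

Step 9
Reactants: 13; 14 2-(bromomethyl)prop-2-enoic acid
Product: 15 (3S,4Z)-5-{[tert-butyl(diphenyl)silyl]oxymethyl}-8-chloro-8-(4,4-dimethoxybutan-2-ylsulfonyl)octa-1,4-dien-3-yl 2-(bromomethyl)prop-2-enoate
Conditions: DCC, DMAP (cat.), CH2Cl2, 0 °C
Reagents that add atoms: none
Why: Steglich esterification with retention at C6 brings in C11, C12 and C13.

Step 10
Reactants: 15
Product: 16 (5R)-3-(bromomethyl)-5-[(1Z)-2-{[tert-butyl(diphenyl)silyl]oxymethyl}-5-chloro-5-(4,4-dimethoxybutan-2-ylsulfonyl)pent-1-en-1-yl]furan-2(5H)-one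
Conditions: second-generation Grubbs catalyst (5 mol%), CH2Cl2, 40 °C
Reagents that add atoms: none
Why: Ring-closing metathesis between the vinyl group and the acrylate alkene closes the butenolide (C7=C11) with loss of ethene; the trisubstituted C4=C5 alkene does not take part.

Step 11
Reactants: 16
Product: 17 3-{[(4Z)-5-[(2R)-4-(bromomethyl)-5-oxo-2,5-dihydrofuran-2-yl]-4-{[tert-butyl(diphenyl)silyl]oxymethyl}-1-chloropent-4-en-1-yl]sulfonyl}butanal
Conditions: TFA, H2O, CH2Cl2, 0 °C
Reagents that add atoms: water, O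
Why: Acid hydrolysis of the dimethyl acetal frees the C8 aldehyde without touching the allylic bromide, the butenolide or the TBDPS ether; 17 is used at once because a β-sulfonyl aldehyde eliminates under base.

Step 12
Reactants: 17
Product: 19 eleven-membered sulfone hydroxy lactone (ring closed at C7–C8), via allylchromium dichloride 18 (not isolated)
Conditions: CrCl2 (8 equiv), THF, rt, high dilution (slow addition of 17)
Reagents that add atoms: none
Why: Chromium Barbier (Nozaki–Hiyama) allylation through 18: γ-attack at C7 in a closed chair transition state occurs anti to the C6 side chain (trans-fused lactone, C7 set from C6), the E-type allyl geometry fixed by the butenolide with the aldehyde residue equatorial gives the anti adduct (C8–OH as in 36), and the allylic transposition releases the exo-methylene lactone while the eleven-membered ring closes.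

Step 13
Reactants: 19
Product: 21 masked macrocycle (8-O-TES ether of the dimethylamine adduct of 19), via triethylsilyl ether 20 (not isolated)
Conditions: TESCl, imidazole, CH2Cl2, 0 °C; then Me2NH (2 M in THF), rt
Reagents that add atoms: chlorotriethylsilane, CC[Si](Cl)(CC)CC; dimethylamine, CNC
Why: Silylation of C8–OH and aza-Michael addition of the amine to the exo-methylene lactone (Mannich-base masking) remove the free alkoxide and the Michael acceptor before the strongly basic key step; the C11 centre formed is erased in step 15.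

Step 14
Reactants: 21
Product: 23 ring-contracted (1(10)E)-germacradienolide (amine-masked; 8-O-TES; 15-O-TBDPS), via episulfone 22 (not isolated)
Conditions: KOtBu (5 equiv), THF, −78 to 0 °C
Reagents that add atoms: none
Why: Ramberg–Bäcklund reaction used as a ring contraction: tert-butoxide reversibly deprotonates the α′-position C10–H of the α-chloro sulfone, the carbanion displaces chloride at C1 by intramolecular 1,3-substitution to give episulfone 22, and cheletropic loss of SO2 from 22 with retention turns the C1–S–C10 unit of the eleven-membered thiacycle into the C1=C10 bond of the ten-membered carbocycle. The closest known reaction type is the Ramberg–Bäcklund contraction of medium-ring α-halo sulfones to cycloalkenes, which has been used to make a trisubstituted ring alkene in a lactone-bearing nine-membered sesquiterpenoid ring. The only ring closed is the three-membered episulfone (3-exo-tet); the ten-membered ring is not cyclised but arises by excision of sulfur from the eleven-membered ring. No stereocentre is created, and all C1/C10 diastereomers of 21 (and both C11 epimers) converge on one product. The step needs E geometry at C1=C10: under the equilibrating alkoxide conditions the chlorine-bearing C1 epimerises, and closure is expected through the transoid arrangement with C2 and C9 on opposite faces of the forming thiirane dioxide, which the trans-fused lactone and the ring-trans C4=C5 alkene favour, so the trans episulfone and hence the E alkene should predominate. The lactone is carried as its Mannich adduct and C8–OH as its TES ether so that no Michael acceptor, free alkoxide or acyl group meets the base.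

Step 15
Reactants: 23
Product: 25 8-O-TES-15-O-TBDPS-protected 8α,15-dihydroxygermacra-1(10),4,11(13)-trien-6α,12-olide, via trimethylammonium iodide 24 (not isolated)
Conditions: MeI, THF/MeOH, rt; then NaHCO3 (aq), rt
Reagents that add atoms: none
Why: Quaternisation of the amine and E1cB (Hofmann-type) elimination regenerate the α-methylene lactone under conditions that leave the silyl ethers and the 1,5-diene alone.

Step 16
Reactants: 25
Product: 26 15-O-TBDPS-protected 8α,15-dihydroxygermacra-1(10),4,11(13)-trien-6α,12-olide (8-OH free)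
Conditions: PPTS, MeOH/CH2Cl2, 0 °C to rt
Reagents that add atoms: none
Why: Acid-catalysed methanolysis cleaves the secondary TES ether selectively; the primary TBDPS ether is stable to these conditions.

Step 17
Reactants: 27 (Z)-but-2-ene-1,4-diyl diacetate
Product: 28 2-oxoethyl acetate
Conditions: O3, CH2Cl2, −78 °C; then Me2S
Reagents that add atoms: ozone, [O-][O+]=O
Why: Ozonolysis with reductive work-up cleaves the symmetrical alkene into two molecules of the aldehyde.

Step 18
Reactants: 28; 29 prop-2-en-1-yl prop-2-enoate (allyl acrylate)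
Product: 30 rac-prop-2-en-1-yl 4-acetoxy-3-hydroxy-2-methylidenebutanoate
Conditions: DABCO, 1,4-dioxane/H2O, rt
Reagents that add atoms: none
Why: Morita–Baylis–Hillman reaction forms the C2′–C3′ bond and gives the whole side-chain skeleton with the 4′-acetate in place; the carbinol is racemic.

Step 19
Reactants: 30
Product: 31 prop-2-en-1-yl (3R)-4-acetoxy-3-hydroxy-2-methylidenebutanoate
Conditions: Burkholderia cepacia lipase (immobilised), vinyl acetate, MTBE, 30 °C, run beyond half conversion
Reagents that add atoms: none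
Why: Lipase-catalysed kinetic resolution by enantioselective transesterification; with the acrylate unit as large group and CH2OAc as medium group the (3S)-alcohol should be acetylated and the required (3R)-alcohol recovered.

Step 20
Reactants: 31
Product: 32 prop-2-en-1-yl (3R)-4-acetoxy-3-{[tert-butyl(dimethyl)silyl]oxy}-2-methylidenebutanoate
Conditions: TBSOTf, 2,6-lutidine, CH2Cl2, −78 to 0 °C
Reagents that add atoms: tert-butyldimethylsilyl trifluoromethanesulfonate, CC(C)(C)[Si](C)(C)OS(=O)(=O)C(F)(F)F
Why: Silylation of the secondary alcohol under non-nucleophilic base leaves the stereocentre and the primary acetate untouched.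

Step 21
Reactants: 32
Product: 33 (3R)-4-acetoxy-3-{[tert-butyl(dimethyl)silyl]oxy}-2-methylidenebutanoic acid
Conditions: Pd(PPh3)4 (5 mol%), HCO2H, Et3N, THF, rt
Reagents that add atoms: none
Why: Palladium-catalysed deallylation (Tsuji–Trost ionisation, formate as hydride donor) frees the acid without a nucleophile that could add to the acrylate or cleave the acetate.

Step 22
Reactants: 26; 33
Product: 35 15-O-TBDPS-3′-O-TBS-protected target, via mixed anhydride 34 (not isolated)
Conditions: 2,4,6-trichlorobenzoyl chloride, Et3N, toluene, rt; then 26, DMAP, rt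
Reagents that add atoms: none
Why: Yamaguchi esterification acylates the hindered C8–OH with retention and without base strong enough to open the lactone or move the acetate.

Step 23
Reactants: 35
Product: 36 target (CNP0219661.4)
Conditions: HF·pyridine, pyridine, THF, 0 °C to rt
Reagents that add atoms: none
Why: Fluoride-mediated desilylation removes the TBDPS and TBS ethers in one operation; the buffered acidic medium avoids 4′-to-3′ acetyl migration and transannular cyclisation of the 1,5-diene.

Compound list
1 | (E)-but-2-enal (crotonaldehyde) | C/C=C/C=O | starting material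
2 | prop-2-ene-1-thiol | C=CCS | starting material
3 | rac-3-(prop-2-en-1-ylsulfanyl)butanal | CC(SCC=C)CC=O | intermediate
4 | rac-1,1-dimethoxy-3-(prop-2-en-1-ylsulfanyl)butane | CC(SCC=C)CC(OC)OC | intermediate
5 | rac-1,1-dimethoxy-3-(prop-2-en-1-ylsulfonyl)butane | CC(CC(OC)OC)S(=O)(=O)CC=C | intermediate
6 | 4-bromofuran-2(5H)-one | O=C1C=C(Br)CO1 | starting material
7 | 9-[3-(4,4-dimethoxybutan-2-ylsulfonyl)propyl]-9-borabicyclo[3.3.1]nonane | CC(CC(OC)OC)S(=O)(=O)CCCB1C2CCCC1CCC2 | intermediate (not isolated)
8 | 4-[3-(4,4-dimethoxybutan-2-ylsulfonyl)propyl]furan-2(5H)-one | CC(CC(OC)OC)S(=O)(=O)CCCC1=CC(=O)OC1 | intermediate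
9 | 4-[3-(4,4-dimethoxybutan-2-ylsulfonyl)propyl]-2,5-dihydrofuran-2-ol (lactol) | CC(CC(OC)OC)S(=O)(=O)CCCC1=CC(O)OC1 | intermediate (not isolated)
10 | (2Z)-2-[3-(4,4-dimethoxybutan-2-ylsulfonyl)propyl]hexa-2,5-diene-1,4-diol | C=CC(O)/C=C(\CO)CCCS(=O)(=O)C(C)CC(OC)OC | intermediate
11 | (4Z)-5-{[tert-butyl(diphenyl)silyl]oxymethyl}-8-(4,4-dimethoxybutan-2-ylsulfonyl)octa-1,4-dien-3-ol, racemic at C3 | C=CC(O)/C=C(\CO[Si](c1ccccc1)(c1ccccc1)C(C)(C)C)CCCS(=O)(=O)C(C)CC(OC)OC | intermediate
12 | (3S,4Z)-5-{[tert-butyl(diphenyl)silyl]oxymethyl}-8-(4,4-dimethoxybutan-2-ylsulfonyl)octa-1,4-dien-3-ol | C=C[C@H](O)/C=C(\CO[Si](c1ccccc1)(c1ccccc1)C(C)(C)C)CCCS(=O)(=O)C(C)CC(OC)OC | intermediate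
13 | (3S,4Z)-5-{[tert-butyl(diphenyl)silyl]oxymethyl}-8-chloro-8-(4,4-dimethoxybutan-2-ylsulfonyl)octa-1,4-dien-3-ol | C=C[C@H](O)/C=C(\CO[Si](c1ccccc1)(c1ccccc1)C(C)(C)C)CCC(Cl)S(=O)(=O)C(C)CC(OC)OC | intermediate
14 | 2-(bromomethyl)prop-2-enoic acid | C=C(CBr)C(=O)O | starting material
15 | 2-(bromomethyl)prop-2-enoate ester of 13 at the C3 (germacrane C6) hydroxyl | C=C[C@H](OC(=O)C(=C)CBr)/C=C(\CO[Si](c1ccccc1)(c1ccccc1)C(C)(C)C)CCC(Cl)S(=O)(=O)C(C)CC(OC)OC | intermediate
16 | (5R)-3-(bromomethyl)-5-[(1Z)-2-{[tert-butyl(diphenyl)silyl]oxymethyl}-5-chloro-5-(4,4-dimethoxybutan-2-ylsulfonyl)pent-1-en-1-yl]furan-2(5H)-one | O=C1O[C@H](/C=C(\CO[Si](c2ccccc2)(c2ccccc2)C(C)(C)C)CCC(Cl)S(=O)(=O)C(C)CC(OC)OC)C=C1CBr | intermediate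
17 | aldehyde from 16: 3-{[(4Z)-5-[(2R)-4-(bromomethyl)-5-oxo-2,5-dihydrofuran-2-yl]-4-{[tert-butyl(diphenyl)silyl]oxymethyl}-1-chloropent-4-en-1-yl]sulfonyl}butanal | O=C1O[C@H](/C=C(\CO[Si](c2ccccc2)(c2ccccc2)C(C)(C)C)CCC(Cl)S(=O)(=O)C(C)CC=O)C=C1CBr | intermediate
18 | allylchromium dichloride of 17 (Cr on the former bromomethyl carbon C13) | O=C1O[C@H](/C=C(\CO[Si](c2ccccc2)(c2ccccc2)C(C)(C)C)CCC(Cl)S(=O)(=O)C(C)CC=O)C=C1C[Cr](Cl)Cl | intermediate (not isolated)
19 | α-methylene-γ-lactone (C6–O–C12, C7–C11) trans-fused to the eleven-membered ring C7–C6–C5=C4–C3–C2–C1(Cl)–SO2–C10(CH3)–C9–C8; 8-OH free, 15-OTBDPS; C6, C7, C8 as in 36 | C=C1C(=O)O[C@@H]2/C=C(\CO[Si](c3ccccc3)(c3ccccc3)C(C)(C)C)CCC(Cl)S(=O)(=O)C(C)C[C@H](O)[C@@H]12 | intermediate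
20 | 8-O-triethylsilyl ether of 19 | C=C1C(=O)O[C@@H]2/C=C(\CO[Si](c3ccccc3)(c3ccccc3)C(C)(C)C)CCC(Cl)S(=O)(=O)C(C)C[C@H](O[Si](CC)(CC)CC)[C@@H]12 | intermediate (not isolated)
21 | 13-(dimethylamino)-11,13-dihydro derivative of 20 (Mannich-base lactone, α-chloro sulfone, eleven-membered ring) | CN(C)CC1C(=O)O[C@@H]2/C=C(\CO[Si](c3ccccc3)(c3ccccc3)C(C)(C)C)CCC(Cl)S(=O)(=O)C(C)C[C@H](O[Si](CC)(CC)CC)[C@@H]12 | intermediate
22 | episulfone: thiirane 1,1-dioxide spanning C1 and C10, fused to the ten-membered carbocycle (C2 and C9 on opposite faces) | CN(C)CC1C(=O)O[C@@H]2/C=C(\CO[Si](c3ccccc3)(c3ccccc3)C(C)(C)C)CCC3S(=O)(=O)C3(C)C[C@H](O[Si](CC)(CC)CC)[C@@H]12 | intermediate (not isolated)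
23 | 13-(dimethylamino)-11,13-dihydro-8-O-TES-15-O-TBDPS derivative of 8α,15-dihydroxygermacra-1(10)E,4-dien-6α,12-olide (ten-membered ring) | CN(C)CC1C(=O)O[C@@H]2/C=C(\CO[Si](c3ccccc3)(c3ccccc3)C(C)(C)C)CC/C=C(\C)C[C@H](O[Si](CC)(CC)CC)[C@@H]12 | intermediate
24 | trimethylammonium iodide of 23 | C[N+](C)(C)CC1C(=O)O[C@@H]2/C=C(\CO[Si](c3ccccc3)(c3ccccc3)C(C)(C)C)CC/C=C(\C)C[C@H](O[Si](CC)(CC)CC)[C@@H]12.[I-] | intermediate (not isolated)
25 | 8-O-TES-15-O-TBDPS-8α,15-dihydroxygermacra-1(10),4,11(13)-trien-6α,12-olide | C=C1C(=O)O[C@@H]2/C=C(\CO[Si](c3ccccc3)(c3ccccc3)C(C)(C)C)CC/C=C(\C)C[C@H](O[Si](CC)(CC)CC)[C@@H]12 | intermediate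
26 | 15-O-TBDPS-8α,15-dihydroxygermacra-1(10),4,11(13)-trien-6α,12-olide | C=C1C(=O)O[C@@H]2/C=C(\CO[Si](c3ccccc3)(c3ccccc3)C(C)(C)C)CC/C=C(\C)C[C@H](O)[C@@H]12 | intermediate
27 | (Z)-but-2-ene-1,4-diyl diacetate | CC(=O)OC/C=C\COC(C)=O | starting material
28 | 2-oxoethyl acetate | CC(=O)OCC=O | intermediate
29 | prop-2-en-1-yl prop-2-enoate (allyl acrylate) | C=CCOC(=O)C=C | starting material
30 | rac-prop-2-en-1-yl 4-acetoxy-3-hydroxy-2-methylidenebutanoate | C=CCOC(=O)C(=C)C(O)COC(C)=O | intermediate
31 | prop-2-en-1-yl (3R)-4-acetoxy-3-hydroxy-2-methylidenebutanoate | C=CCOC(=O)C(=C)[C@@H](O)COC(C)=O | intermediate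
32 | prop-2-en-1-yl (3R)-4-acetoxy-3-{[tert-butyl(dimethyl)silyl]oxy}-2-methylidenebutanoate | C=CCOC(=O)C(=C)[C@@H](O[Si](C)(C)C(C)(C)C)COC(C)=O | intermediate
33 | (3R)-4-acetoxy-3-{[tert-butyl(dimethyl)silyl]oxy}-2-methylidenebutanoic acid | OC(=O)C(=C)[C@@H](O[Si](C)(C)C(C)(C)C)COC(C)=O | intermediate
34 | mixed anhydride of 33 and 2,4,6-trichlorobenzoic acid | O=C(OC(=O)C(=C)[C@@H](O[Si](C)(C)C(C)(C)C)COC(C)=O)c1c(Cl)cc(Cl)cc1Cl | intermediate (not isolated)
35 | 15-O-TBDPS-3′-O-TBS derivative of 36 | C=C1C(=O)O[C@@H]2/C=C(\CO[Si](c3ccccc3)(c3ccccc3)C(C)(C)C)CC/C=C(\C)C[C@H](OC(=O)C(=C)[C@@H](O[Si](C)(C)C(C)(C)C)COC(C)=O)[C@@H]12 | intermediate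
36 | (3aR,4S,6E,10Z,11aR)-10-(hydroxymethyl)-6-methyl-3-methylidene-2-oxo-2,3,3a,4,5,8,9,11a-octahydrocyclodeca[b]furan-4-yl (3R)-4-acetoxy-3-hydroxy-2-methylidenebutanoate | C=C1C(=O)O[C@@H]2/C=C(\CO)CC/C=C(\C)C[C@H](OC(=O)C(=C)[C@@H](O)COC(C)=O)[C@@H]12 | target

Total step count: 23 (steps 1–16 main line, steps 17–21 side-chain acid, steps 22–23 union and deprotection).
Longest linear sequence: 18 steps (steps 1–16, 22, 23).

Steps most likely to fail

Step 14. What may go wrong: loss of geometric control during episulfone formation, so that the contraction delivers the Z alkene at C1=C10, or erosion of material by base before the α′-carbanion closes. Fallback: the contraction is no longer asked to set the geometry. Setting out from 21, the same extrusion is accepted with whatever geometry it gives, and the (1(10)Z)-configured ring-contracted amine adduct F1 is then converted into the E isomer by sensitised photochemical Z-to-E isomerisation (UV irradiation, degassed solution, high-energy triplet sensitiser such as acetone), a correction known for Z-configured C1=C10 bonds in germacranolide macrocycles. The route is rejoined at 23.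

Step 12. What may go wrong: oligomerisation in competition with ring closure, or addition through the alternative transition state with the aldehyde residue axial, giving poor facial selectivity at the aldehyde and hence the wrong configuration at C8. Fallback: the C8 centre is corrected after ring closure instead of being set in it. Setting out from 17, the cyclisation is run as before and the C8-epimeric hydroxy lactone F2 is inverted by a Mitsunobu reaction with chloroacetic acid (PPh3, DIAD, THF, 0 °C) to the 8-O-chloroacetate with the required configuration F3. The chloroacetate is then removed under neutral conditions (thiourea, NaHCO3, EtOH), which spare the lactone and the exo-methylene group, and the route is rejoined at 19.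

Step 10. What may go wrong: catalyst decomposition by the allylic bromide, or sluggish closure onto the 1,1-disubstituted acrylate alkene. Fallback: the bromide is introduced after, not before, the metathesis. Setting out from 13, Steglich esterification with 2-{[tert-butyl(dimethyl)silyl]oxymethyl}prop-2-enoic acid gives the silyloxymethyl acrylate ester F4. Ring-closing metathesis (second-generation Grubbs catalyst) gives the 3-(silyloxymethyl)butenolide F5, and selective methanolysis of the primary TBS ether (PPTS, MeOH) gives the 3-(hydroxymethyl)butenolide F6. Appel bromination (CBr4, PPh3, CH2Cl2, 0 °C) then rejoins the route at 16.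

Further compounds
F1 | step 14 | (1(10)Z) isomer of 23 | CN(C)CC1C(=O)O[C@@H]2/C=C(\CO[Si](c3ccccc3)(c3ccccc3)C(C)(C)C)CC/C=C(/C)C[C@H](O[Si](CC)(CC)CC)[C@@H]12
F2 | step 12 | C8 epimer of 19 | C=C1C(=O)O[C@@H]2/C=C(\CO[Si](c3ccccc3)(c3ccccc3)C(C)(C)C)CCC(Cl)S(=O)(=O)C(C)C[C@@H](O)[C@@H]12
F3 | step 12 | 8-O-chloroacetate of 19 | C=C1C(=O)O[C@@H]2/C=C(\CO[Si](c3ccccc3)(c3ccccc3)C(C)(C)C)CCC(Cl)S(=O)(=O)C(C)C[C@H](OC(=O)CCl)[C@@H]12
F4 | step 10 | 2-{[tert-butyl(dimethyl)silyl]oxymethyl}prop-2-enoate ester of 13 | C=C[C@H](OC(=O)C(=C)CO[Si](C)(C)C(C)(C)C)/C=C(\CO[Si](c1ccccc1)(c1ccccc1)C(C)(C)C)CCC(Cl)S(=O)(=O)C(C)CC(OC)OC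
F5 | step 10 | analogue of 16 with CH2OTBS in place of CH2Br | O=C1O[C@H](/C=C(\CO[Si](c2ccccc2)(c2ccccc2)C(C)(C)C)CCC(Cl)S(=O)(=O)C(C)CC(OC)OC)C=C1CO[Si](C)(C)C(C)(C)C
F6 | step 10 | analogue of 16 with CH2OH in place of CH2Br | O=C1O[C@H](/C=C(\CO[Si](c2ccccc2)(c2ccccc2)C(C)(C)C)CCC(Cl)S(=O)(=O)C(C)CC(OC)OC)C=C1CO
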